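(The earlier runs and the new flask were computed on assumed constants; noise was put on by code.)

Early in the cedar run, intermediate and product together stood at 36.6 % of the solid substrate charged after 0.417 min, and at 101 % after 2.00 min. The larch run stopped at 75.0 %, with 0.75 equiv of coupling partner charged.

common to all: solid substrate 0.25 M

| run | coupling partner | temperature | remark | time |
|---|---|---|---|---|
| larch | 0.75 equiv | 35 °C | run made earlier |  |
| cedar | 3 equiv | 60 °C | run made earlier |  |
| blue | 1.50 equiv | 80 °C |  | 2.5 min |
| violet | 1.50 equiv | 40 °C |  | 2.5 min |
| grey | 1.50 equiv | 60 °C |  | 2.5 min |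

- larch (time / min: intermediate / %, product / %): 1.50: 10.1, 27.9; 4.00: 12.7, 53.2; 6.00: 15.2, 55.7; 10.0: 15.1, 59.8; 15.0: 14.4, 59.0; 20.0: 15.4, 60.4; 25.0: 15.9, 59.1
- cedar (time / min: intermediate / %, product / %): 0.417: 4.8, 31.8; 1.00: 23.2, 71.8; 2.00: 24.3, 76.2; 2.50: 23.7, 77.7; 4.00: 22.8, 75.6; 5.00: 23.5, 74.6; 6.00: 25.2, 75.8

(standard deviation of a reading: 1 percentage point)

- as a solid, counted per litre of solution: solid substrate
- on the list of suspects stand: intermediate <-> product + by-product; solid substrate <-> starting material; starting material + coupling partner <-> intermediate
- at the start none of the solid substrate is in solution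
- what has only dissolved of solid substrate counts as not reacted

* the flask that comes out highest in amount of intermediate, in percent of the solid substrate charged, or "all alike" when all lie within 1.5 percentage points (blue / violet / grey / all alike)
* intermediate at the end, in percent of the solid substrate charged, blue
* intermediate at the end, in percent of the solid substrate charged, violet
* intermediate at the end, in percent of the solid substrate charged, grey

The new flasks hold 1.50 equiv of coupling partner, more than larch and above one equivalent. So I kept the ledger in solid substrate, the limiting reagent. I booked each mole as intermediate or as product, and each product brings one by-product. The plateau of cedar gives the split, read from its readings at 2.00 min and 6.00 min: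

[product] = [by-product] = 0.190 M

[intermediate] = 0.0619 M

I call K = [product][by-product]/[intermediate] the split quotient:

K = 0.583 M

Larch, at a different temperature, reads 0.592 M, close to cedar. I closed the books with every mole of the 0.25 M booked to those two entries:

[product] = 0.189 M

product 75.6 %, intermediate 24.4 %

That is my own figure, with nothing booked as starting material. Violet was my doubtful flask, since larch, near its temperature, showed 38.0 % after 1.50 min.

The forecast gave blue 24 %, violet 23 % and grey 23.8 %, so all alike, and it held “so K is temperature-independent”.

The flasks gave blue 22.2 %, violet 23.0 % and grey 23.2 %, so all alike: the spread of 1.00 percentage point lies inside the margin.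

    intermediate ⇌ product + by-product (K = 0.580 M, k = 0.120 s⁻¹, Ea = 86.0 kJ mol⁻¹, ΔH = 1.00 kJ mol⁻¹)
    solid substrate ⇌ starting material, rate k2*(cs2 - [starting material]) while solid is left; crystals form when [starting material] > cs2 (solubility = 0.0720 M, k = 0.0690 s⁻¹)
    starting material + coupling partner ⇌ intermediate (K = 130 M⁻¹, k = 0.210 M⁻¹ s⁻¹, Ea = 44.0 kJ mol⁻¹, ΔH = −29.0 kJ mol⁻¹)
    (constants at 40 °C)

At 2.50 min, grey held 2.66 % as starting material. With that entry taken off, K gives 23.4 % intermediate, against 23.2 % found. The neighbouring flask is grey with 0.62 M of solid substrate. At 2.50 min, 7.1 % of its charge was still solid or dissolved. The same reckoning on the rest gives 35.3 % intermediate. The neighbour held 35.1 %.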